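**Plan**
Ring numbering of the target: C1 benzoyl, C2 OH, C3 prenyl, C4 OH, C5 prenyl, C6 OMe.
Retrosynthesis: C2–OH goes back to C2–Br and C4–OH to its silyl ether; the benzene ring is then cut at C1–C6 and C2–C3.
Enabling feature: C3–C4–C5–C6 are the diene carbons of a 2-silyloxy-4-methoxycyclohexa-1,3-diene (its CH2–CH2 unit leaves as ethylene), and C1–C2 are the alkyne carbons of a 3-bromo-ynone that already carries the benzoyl group.
Forward: cyclohexane-1,3-dione is C2-prenylated, O-methylated, prenylated at the α′ carbon and silylated (steps 1–4); benzoyl chloride and bis(trimethylsilyl)acetylene give the bromoynone (steps 5–6); the benzene ring, the only ring built, arises in step 7; step 8 exchanges Br for OH and removes the silyl group.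
Stereochemistry: the target has no stereocentre; 6 and 13 are racemic and their stereocentres vanish in steps 4 and 7.

Key step: step 7

**Route**

Step 1
Reactants: 1 cyclohexane-1,3-dione; 2 1-bromo-3-methylbut-2-ene (prenyl bromide)
Product: 3 2-(3-methylbut-2-enyl)cyclohexane-1,3-dione
Conditions: KOH, H2O, 0 °C to rt
Reagents that add atoms: none
Why: SN2 C-alkylation of the stabilised 1,3-dione enolate by the allylic bromide, favoured over O-alkylation in water because the enolate oxygens are hydrogen-bonded.

Step 2
Reactants: 3 2-(3-methylbut-2-enyl)cyclohexane-1,3-dione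
Product: 4 3-methoxy-2-(3-methylbut-2-enyl)cyclohex-2-en-1-one
Conditions: Me2SO4, K2CO3, acetone, reflux
Reagents that add atoms: dimethyl sulfate, COS(=O)(=O)OC
Why: O-alkylation of the 2-substituted dione enolate by the hard electrophile dimethyl sulfate gives the vinylogous ester, and the basic medium avoids acid-induced cyclisation of the prenyl group onto the enol oxygen.

Step 3
Reactants: 4 3-methoxy-2-(3-methylbut-2-enyl)cyclohex-2-en-1-one; 2 1-bromo-3-methylbut-2-ene
Product: 6 3-methoxy-2,6-bis(3-methylbut-2-enyl)cyclohex-2-en-1-one (racemic), via lithium dienolate 5 (not isolated)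
Conditions: LiN(iPr)2 (commercial solution), THF, −78 °C; then 2, DMPU, −78 to 0 °C
Reagents that add atoms: none
Why: Stork–Danheiser alkylation, in which the amide base removes the α′ proton at C6 kinetically and the cross-conjugated dienolate is alkylated by the allylic bromide (SN2); the new C6 stereocentre forms racemic and is erased in step 4.

Step 4
Reactants: 6 3-methoxy-2,6-bis(3-methylbut-2-enyl)cyclohex-2-en-1-one
Product: 8 2-(tert-butyldimethylsilyloxy)-4-methoxy-1,3-bis(3-methylbut-2-enyl)cyclohexa-1,3-diene, via lithium dienolate 7 (not isolated)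
Conditions: LiN(iPr)2 (commercial solution), THF, −78 °C; then TBSCl, DMPU, −78 °C to rt; pentane, filtration, used without chromatography
Reagents that add atoms: tert-butyldimethylsilyl chloride, CC(C)(C)[Si](C)(C)Cl
Why: Kinetic enolisation takes the single remaining α′ proton, and the lithium dienolate is O-silylated by the silyl chloride (silyl enol ether formation) to give the 1-methoxy-3-silyloxy diene.

Step 5
Reactants: 9 benzoyl chloride; 10 bis(trimethylsilyl)acetylene
Product: 11 1-phenyl-3-(trimethylsilyl)prop-2-yn-1-one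
Conditions: AlCl3, CH2Cl2, 0 °C
Reagents that add atoms: none
Why: Friedel–Crafts acylation of an alkynylsilane with ipso-substitution of one silyl group; the deactivated ynone does not react a second time.

Step 6
Reactants: 11 1-phenyl-3-(trimethylsilyl)prop-2-yn-1-one
Product: 12 3-bromo-1-phenylprop-2-yn-1-one
Conditions: NBS, AgNO3 (cat.), acetone, rt, dark; aqueous work-up
Reagents that add atoms: N-bromosuccinimide, O=C1CCC(=O)N1Br
Why: Silver-catalysed bromodesilylation, in which AgNO3 turns the alkynylsilane into a silver acetylide that NBS brominates, a standard way from silylalkynes to 1-bromoalkynes that avoids the base-sensitive free ynone.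

Step 7
Reactants: 8 2-(tert-butyldimethylsilyloxy)-4-methoxy-1,3-bis(3-methylbut-2-enyl)cyclohexa-1,3-diene; 12 3-bromo-1-phenylprop-2-yn-1-one
Product: 14 [2-bromo-4-(tert-butyldimethylsilyloxy)-6-methoxy-3,5-bis(3-methylbut-2-enyl)phenyl](phenyl)methanone, via bicyclo[2.2.2]octadiene adduct 13 (not isolated)
Conditions: o-xylene, BHT (cat.), 80 °C, then reflux (about 145 °C) under an argon stream
Reagents that add atoms: none
Why: A thermal [4+2] cycloaddition of the electron-rich diene to the electron-poor bromoynone forms C6–C1 and C3–C2 and gives bicyclo[2.2.2]octa-2,5-diene 13, which on further heating loses its saturated two-carbon bridge as ethylene in a retro-[4+2] step; the closest known reaction type is the Alder–Rickert benzannulation of 2-silyloxycyclohexa-1,3-dienes with acetylenic ketones and esters. The benzene ring is closed by an intermolecular suprafacial [4+2] annulation of four diene carbons with two alkyne carbons, not by cyclisation of a chain, and it becomes aromatic without any oxidant. The two bridgehead stereocentres of 13 are fixed relative to each other by the bicycle, form racemic and vanish on ethylene loss, so no stereocontrol is needed. The selectivity that matters is regiochemical: the methoxy and the silyloxy group both place the largest HOMO coefficient on the prenyl-bearing terminus (future C3), and the ynone LUMO is largest at the bromine-bearing β-carbon, so C3 should bond to C–Br and the methoxy-bearing terminus (future C6) to the acyl-bearing carbon. Chemoselectivity for the ynone over the isolated prenyl alkenes follows from electron demand, and only the CH2–CH2 bridge can leave as a stable alkene while giving an arene.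

Step 8
Reactants: 14 [2-bromo-4-(tert-butyldimethylsilyloxy)-6-methoxy-3,5-bis(3-methylbut-2-enyl)phenyl](phenyl)methanone
Product: 16 [2,4-dihydroxy-6-methoxy-3,5-bis(3-methylbut-2-enyl)phenyl](phenyl)methanone, via bromophenol 15 (not isolated)
Conditions: KOH, degassed 1,4-dioxane/H2O, 60 °C; then Pd2(dba)3 (cat.), tBuXPhos (cat.), 100 °C; aq. NH4Cl work-up
Reagents that add atoms: potassium hydroxide, [K+].[OH-]
Why: Hydroxide first cleaves the aryl silyl ether (a phenoxide para to the ketone leaves silicon easily), and zerovalent palladium with the bulky biarylphosphine then inserts into the C2–Br bond next to the benzoyl group, exchanges bromide for hydroxide and forms C2–O by reductive elimination, which is the known palladium-catalysed hydroxylation of aryl bromides with KOH; the prenyl alkenes and the diaryl ketone are inert to aqueous base.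

**Compound list**
1 | cyclohexane-1,3-dione | O=C1CCCC(=O)C1 | starting material
2 | 1-bromo-3-methylbut-2-ene (prenyl bromide) | CC(C)=CCBr | starting material
3 | 2-(3-methylbut-2-enyl)cyclohexane-1,3-dione | O=C1CCCC(=O)C1CC=C(C)C | intermediate
4 | 3-methoxy-2-(3-methylbut-2-enyl)cyclohex-2-en-1-one | COC1=C(CC=C(C)C)C(=O)CCC1 | intermediate
5 | lithium 5-methoxy-6-(3-methylbut-2-enyl)cyclohexa-1,5-dien-1-olate | COC1=C(CC=C(C)C)C(O[Li])=CCC1 | intermediate (not isolated)
6 | 3-methoxy-2,6-bis(3-methylbut-2-enyl)cyclohex-2-en-1-one (racemic) | COC1=C(CC=C(C)C)C(=O)C(CC=C(C)C)CC1 | intermediate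
7 | lithium 5-methoxy-2,6-bis(3-methylbut-2-enyl)cyclohexa-1,5-dien-1-olate | COC1=C(CC=C(C)C)C(O[Li])=C(CC=C(C)C)CC1 | intermediate (not isolated)
8 | 2-(tert-butyldimethylsilyloxy)-4-methoxy-1,3-bis(3-methylbut-2-enyl)cyclohexa-1,3-diene | COC1=C(CC=C(C)C)C(O[Si](C)(C)C(C)(C)C)=C(CC=C(C)C)CC1 | intermediate
9 | benzoyl chloride | O=C(Cl)c1ccccc1 | starting material
10 | bis(trimethylsilyl)acetylene | C[Si](C)(C)C#C[Si](C)(C)C | starting material
11 | 1-phenyl-3-(trimethylsilyl)prop-2-yn-1-one | C[Si](C)(C)C#CC(=O)c1ccccc1 | intermediate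
12 | 3-bromo-1-phenylprop-2-yn-1-one | O=C(C#CBr)c1ccccc1 | intermediate
13 | [3-bromo-5-(tert-butyldimethylsilyloxy)-1-methoxy-4,6-bis(3-methylbut-2-enyl)bicyclo[2.2.2]octa-2,5-dien-2-yl](phenyl)methanone (racemic) | COC12CCC(CC=C(C)C)(C(Br)=C1C(=O)c1ccccc1)C(O[Si](C)(C)C(C)(C)C)=C2CC=C(C)C | intermediate (not isolated)
14 | [2-bromo-4-(tert-butyldimethylsilyloxy)-6-methoxy-3,5-bis(3-methylbut-2-enyl)phenyl](phenyl)methanone | COc1c(CC=C(C)C)c(O[Si](C)(C)C(C)(C)C)c(CC=C(C)C)c(Br)c1C(=O)c1ccccc1 | intermediate
15 | [2-bromo-4-hydroxy-6-methoxy-3,5-bis(3-methylbut-2-enyl)phenyl](phenyl)methanone (present as its potassium phenoxide) | COc1c(CC=C(C)C)c(O)c(CC=C(C)C)c(Br)c1C(=O)c1ccccc1 | intermediate (not isolated)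
16 | [2,4-dihydroxy-6-methoxy-3,5-bis(3-methylbut-2-enyl)phenyl](phenyl)methanone | COc1c(CC=C(C)C)c(O)c(CC=C(C)C)c(O)c1C(=O)c1ccccc1 | target

**Count**
Total steps: 8. Longest linear sequence: 6 steps (1, 2, 3, 4, 7, 8); steps 5 and 6 form the second branch.

**Steps most likely to fail**

Step 7. Bond formation at the two fully substituted diene termini may be so slow that desilylation of the dienol ether, hydrogen shifts within the diene or oligomerisation of the bromoynone take over. The fallback sets out from 4 and postpones one prenyl group. The dienolate 5 is O-silylated (TBSCl, DMPU) to give 2-(tert-butyldimethylsilyloxy)-4-methoxy-3-(3-methylbut-2-enyl)cyclohexa-1,3-diene F1, whose nucleophilic terminus is an unhindered CH. Heating F1 with 12 in o-xylene should lead, through the adduct [3-bromo-5-(tert-butyldimethylsilyloxy)-1-methoxy-6-(3-methylbut-2-enyl)bicyclo[2.2.2]octa-2,5-dien-2-yl](phenyl)methanone F2 and loss of ethylene, to [2-bromo-4-(tert-butyldimethylsilyloxy)-6-methoxy-5-(3-methylbut-2-enyl)phenyl](phenyl)methanone F3. Treatment as in step 8 should pass through [2-bromo-4-hydroxy-6-methoxy-5-(3-methylbut-2-enyl)phenyl](phenyl)methanone F4 and give [4,6-dihydroxy-2-methoxy-3-(3-methylbut-2-enyl)phenyl](phenyl)methanone F5. C-Prenylation of F5 with 2 (aqueous KOH, 0 °C) at the only free ring carbon, which lies between the two hydroxyl groups, comes back to the route at 16.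

Step 8. At the crowded, hexasubstituted arylpalladium intermediate, hydroxide transfer and C–O reductive elimination may be slow, so that protodebromination in hot aqueous base dominates. The fallback sets out from 14 and makes the C2–O bond by way of boron. Miyaura borylation (Pd(OAc)2, SPhos, B2pin2, KOAc, dioxane, 80 °C), which runs under weakly basic anhydrous conditions and leaves the silyl ether in place, should give phenyl[4-(tert-butyldimethylsilyloxy)-2-methoxy-3,5-bis(3-methylbut-2-enyl)-6-(4,4,5,5-tetramethyl-1,3,2-dioxaborolan-2-yl)phenyl]methanone F6. Oxidation with NaBO3·4H2O in THF/H2O at rt, which spares the prenyl alkenes, should give [4-(tert-butyldimethylsilyloxy)-2-hydroxy-6-methoxy-3,5-bis(3-methylbut-2-enyl)phenyl](phenyl)methanone F7. Fluoride cleavage (Bu4NF, THF, 0 °C) comes back to the route at 16.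

Step 4. O-Silylation of the hindered tetrasubstituted enolate may stay incomplete, and the dienol ether may hydrolyse back to 6 during isolation. The fallback sets out from 6 and replaces the silyl dienol ether by an enol ester that tolerates water and chromatography. The dienolate 7 is quenched with acetic anhydride to give 4-methoxy-1,3-bis(3-methylbut-2-enyl)cyclohexa-1,3-dien-2-yl acetate F8. Heating F8 with 12 in o-xylene should give, through the adduct [3-bromo-2-benzoyl-1-methoxy-4,6-bis(3-methylbut-2-enyl)bicyclo[2.2.2]octa-2,5-dien-5-yl] acetate F9 and loss of ethylene, 4-benzoyl-3-bromo-5-methoxy-2,6-bis(3-methylbut-2-enyl)phenyl acetate F10. The KOH of the first stage of step 8 saponifies F10, and the sequence comes back to the route at 15.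

**Further compounds**
F1 | step 7 | 2-(tert-butyldimethylsilyloxy)-4-methoxy-3-(3-methylbut-2-enyl)cyclohexa-1,3-diene | COC1=C(CC=C(C)C)C(O[Si](C)(C)C(C)(C)C)=CCC1
F2 | step 7 | [3-bromo-5-(tert-butyldimethylsilyloxy)-1-methoxy-6-(3-methylbut-2-enyl)bicyclo[2.2.2]octa-2,5-dien-2-yl](phenyl)methanone (racemic) | COC12CCC(C(Br)=C1C(=O)c1ccccc1)C(O[Si](C)(C)C(C)(C)C)=C2CC=C(C)C
F3 | step 7 | [2-bromo-4-(tert-butyldimethylsilyloxy)-6-methoxy-5-(3-methylbut-2-enyl)phenyl](phenyl)methanone | COc1c(CC=C(C)C)c(O[Si](C)(C)C(C)(C)C)cc(Br)c1C(=O)c1ccccc1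
F4 | step 7 | [2-bromo-4-hydroxy-6-methoxy-5-(3-methylbut-2-enyl)phenyl](phenyl)methanone | COc1c(CC=C(C)C)c(O)cc(Br)c1C(=O)c1ccccc1
F5 | step 7 | [4,6-dihydroxy-2-methoxy-3-(3-methylbut-2-enyl)phenyl](phenyl)methanone | COc1c(CC=C(C)C)c(O)cc(O)c1C(=O)c1ccccc1
F6 | step 8 | phenyl[4-(tert-butyldimethylsilyloxy)-2-methoxy-3,5-bis(3-methylbut-2-enyl)-6-(4,4,5,5-tetramethyl-1,3,2-dioxaborolan-2-yl)phenyl]methanone | COc1c(CC=C(C)C)c(O[Si](C)(C)C(C)(C)C)c(CC=C(C)C)c(B2OC(C)(C)C(C)(C)O2)c1C(=O)c1ccccc1
F7 | step 8 | [4-(tert-butyldimethylsilyloxy)-2-hydroxy-6-methoxy-3,5-bis(3-methylbut-2-enyl)phenyl](phenyl)methanone | COc1c(CC=C(C)C)c(O[Si](C)(C)C(C)(C)C)c(CC=C(C)C)c(O)c1C(=O)c1ccccc1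
F8 | step 4 | 4-methoxy-1,3-bis(3-methylbut-2-enyl)cyclohexa-1,3-dien-2-yl acetate | COC1=C(CC=C(C)C)C(OC(C)=O)=C(CC=C(C)C)CC1
F9 | step 4 | [3-bromo-2-benzoyl-1-methoxy-4,6-bis(3-methylbut-2-enyl)bicyclo[2.2.2]octa-2,5-dien-5-yl] acetate (racemic) | COC12CCC(CC=C(C)C)(C(Br)=C1C(=O)c1ccccc1)C(OC(C)=O)=C2CC=C(C)C
F10 | step 4 | 4-benzoyl-3-bromo-5-methoxy-2,6-bis(3-methylbut-2-enyl)phenyl acetate | COc1c(CC=C(C)C)c(OC(C)=O)c(CC=C(C)C)c(Br)c1C(=O)c1ccccc1
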